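**Plan**

- Retrosynthesis: the protecting groups and the C4 carbonyl are taken back first (C4=O to C4–OMe), then ring C is cut at O1–C2 and C3–C4 in one [4+2] disconnection. This leaves a ring A salicylaldehyde and a two-carbon (E)-enol ester that carries ring B.
- Enabling feature: ring C is a pyran fused to the phenol-derived ring A, and the bonds O1–C2 and C3–C4 lie across ring C from each other. O1–C8a–C4a–C4 can therefore act as an ortho-quinone methide heterodiene and C2–C3 as an alkene whose (E)-geometry matches the trans C2/C3 pair.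
- Forward: ring A aldehyde by twofold C-prenylation of 2,4,6-trihydroxybenzaldehyde and bis-MOM capping; the C2–C3 unit by boron–Wittig olefination of 4-(MOM-oxy)benzaldehyde and copper-catalysed C–O coupling with benzoic acid.
- Ring C closes in step 7. The benzoate is then exchanged for a TBS ether, so that no acyl group can participate or migrate when C4 is ionised and no base meets the ketone. C4–OMe is hydrolysed and oxidised, and all protecting groups fall in one acidic step.
- Stereochemistry: C2 and C3 are both set in the cycloaddition (trans from the alkene geometry, absolute sense from the chiral phosphoric acid); the transient C4 centre is erased by oxidation.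

Key step: step 7

Assumption: the sense of induction of the chiral acid in step 7 cannot be assigned in advance; the enantiomer of the acid that gives 13 is chosen by trial. (Prenyl = 3-methylbut-2-en-1-yl; MOM = methoxymethyl; TBS = tert-butyldimethylsilyl.)

**Route**

Step 1
Reactants: 1 2,4,6-trihydroxybenzaldehyde; 2 prenyl bromide (1-bromo-3-methylbut-2-ene)
Product: 3 2,4,6-trihydroxy-3,5-diprenylbenzaldehyde
Conditions: 2 (2.1 equiv), 10% aq. KOH, 0 °C
Reagents that add atoms: none
Why: Base-mediated C-prenylation of an acylphloroglucinol: in water the phenoxide reacts at carbon, the two free ring positions are equivalent by symmetry and both are filled, and limiting the bromide to two equivalents should curb geminal over-alkylation.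

Step 2
Reactants: 3 2,4,6-trihydroxy-3,5-diprenylbenzaldehyde
Product: 4 2-hydroxy-4,6-bis(methoxymethoxy)-3,5-diprenylbenzaldehyde
Conditions: MOMCl (2.2 equiv), i-Pr2NEt, CH2Cl2, 0 °C
Reagents that add atoms: chloromethyl methyl ether, COCCl
Why: Selective MOM ether formation: the para hydroxyl and one of the two equivalent ortho hydroxyls are alkylated, while the remaining ortho hydroxyl is hydrogen-bonded to the formyl group and should stay free, as is usual for 2,4,6-trihydroxyaryl carbonyl compounds.

Step 3
Reactants: 5 4-hydroxybenzaldehyde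
Product: 6 4-(methoxymethoxy)benzaldehyde
Conditions: MOMCl, i-Pr2NEt, CH2Cl2, 0 °C to rt
Reagents that add atoms: chloromethyl methyl ether, COCCl
Why: Routine O-alkylation of a phenol; the MOM ether keeps ring B a strong para donor, which the regiochemistry of step 7 depends on.

Step 4
Reactants: 6 4-(methoxymethoxy)benzaldehyde; 7 bis(4,4,5,5-tetramethyl-1,3,2-dioxaborolan-2-yl)methane
Product: 8 (E)-2-[4-(methoxymethoxy)phenyl]ethenylboronic acid pinacol ester
Conditions: 7, lithium 2,2,6,6-tetramethylpiperidide (LiTMP), THF, 0 °C; then 6, −78 °C to rt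
Reagents that add atoms: none
Why: Boron–Wittig reaction: the α-boryl carbanion of 7 adds to the non-enolisable aldehyde and syn B–O elimination from the adduct should give the trans alkenyl boronate.

Step 5
Reactants: 8 (E)-2-[4-(methoxymethoxy)phenyl]ethenylboronic acid pinacol ester
Product: 9 potassium (E)-trifluoro{2-[4-(methoxymethoxy)phenyl]ethenyl}borate
Conditions: KHF2, MeOH–H2O, rt
Reagents that add atoms: potassium hydrogen difluoride, [K+].[F-].F
Why: Ligand exchange at boron with bifluoride gives the trifluoroborate salt with the alkene geometry untouched; the aryl MOM ether tolerates the weakly acidic medium at room temperature.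

Step 6
Reactants: 9 potassium (E)-trifluoro{2-[4-(methoxymethoxy)phenyl]ethenyl}borate
Product: 10 (E)-2-[4-(methoxymethoxy)phenyl]ethenyl benzoate
Conditions: PhCO2H, CuBr (10 mol%), 4-(dimethylamino)pyridine (20 mol%), 4 Å MS, O2 (1 atm), CH2Cl2, rt to 40 °C
Reagents that add atoms: benzoic acid, O=C(O)c1ccccc1
Why: Oxidative copper-catalysed C–O coupling of an alkenyl trifluoroborate with a carboxylic acid (Chan–Lam type) proceeds with retention at the alkenyl carbon, so the (E)-enol ester should be obtained as a single geometric isomer.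

Step 7
Reactants: 4 2-hydroxy-4,6-bis(methoxymethoxy)-3,5-diprenylbenzaldehyde; 10 (E)-2-[4-(methoxymethoxy)phenyl]ethenyl benzoate
Product: 13 (2R,3S)-4-methoxy-5,7-bis(methoxymethoxy)-2-[4-(methoxymethoxy)phenyl]-6,8-diprenylchroman-3-yl benzoate (2,3-trans with the spatial arrangement of the target; mixture of C4 epimers), via dimethyl acetal 11 (not isolated), via ortho-quinone methide 12 (not isolated)
Conditions: 3,3'-bis(2,4,6-triisopropylphenyl)-1,1'-binaphthyl-2,2'-diyl hydrogen phosphate (10 mol%; enantiomer selected for the (2R,3S) product), HC(OMe)3 (1.5 equiv), 10 (1.5 equiv), 5 Å MS, toluene, 0 °C to rt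
Reagents that add atoms: trimethyl orthoformate, COC(OC)OC
Why: Proposed new method: the acid catalyses acetalisation of 4 by the orthoformate and ionisation of acetal 11 (loss of methanol) to the phosphate-paired, O-protonated form of ortho-quinone methide 12, whose heterodiene O1–C8a–C4a–C4 undergoes an asynchronous inverse-electron-demand hetero-Diels–Alder reaction with 10, the benzoate-bearing alkene carbon bonding to C4 because the developing positive charge then sits on the p-alkoxybenzylic carbon that the phenol oxygen closes on. The closest known reactions are acid-catalysed [4+2] cycloadditions of salicylaldehyde-acetal-derived ortho-quinone methides with styrenes and chiral Brønsted acid catalysed ortho-quinone methide cycloadditions with styrenes and enamides; an enol ester partner under chiral-acid control is the untested element. Ring C is closed as a six-membered ring in the [4+2] mode (in the stepwise limit, 6-endo capture of the benzylic cation by O1). C2 and C3 should emerge trans because the (E)-geometry of 10 is transferred suprafacially and a stepwise pathway would also favour the diequatorial aryl/benzoyloxy arrangement, while the absolute configuration is set by the chiral phosphate, which holds the heterodiene by hydrogen bond and ion pair and shields one of its faces. Regioselectivity rests on the p-alkoxybenzyl cation outweighing acyloxy stabilisation (the enol ester behaves like an oxygenated anethole), and chemoselectivity on ring A carrying no free C–H, on all phenols except O1 being capped and on an acid too weak to protonate the prenyl alkenes. Because the C4 centre is erased later, the enantiomeric purity of C2/C3 requires facial control at the heterodiene coupled to a single endo/exo mode; otherwise the C4 epimers of 13 would be separated at this stage.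

Step 8
Reactants: 13 (2R,3S)-4-methoxy-5,7-bis(methoxymethoxy)-2-[4-(methoxymethoxy)phenyl]-6,8-diprenylchroman-3-yl benzoate
Product: 14 (2R,3S)-4-methoxy-5,7-bis(methoxymethoxy)-2-[4-(methoxymethoxy)phenyl]-6,8-diprenylchroman-3-ol (C4 epimers)
Conditions: K2CO3 (0.3 equiv), MeOH, rt
Reagents that add atoms: none
Why: Base-catalysed transesterification (Zemplén-type methanolysis) removes the benzoate at a stage where there is no C4 carbonyl, so no enolisable or ring-opening-prone centre is exposed to base and C2/C3 are untouched.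

Step 9
Reactants: 14 (2R,3S)-4-methoxy-5,7-bis(methoxymethoxy)-2-[4-(methoxymethoxy)phenyl]-6,8-diprenylchroman-3-ol
Product: 15 tert-butyl{[(2R,3S)-4-methoxy-5,7-bis(methoxymethoxy)-2-[4-(methoxymethoxy)phenyl]-6,8-diprenylchroman-3-yl]oxy}dimethylsilane (C4 epimers)
Conditions: TBSCl, imidazole, DMF, 40 °C
Reagents that add atoms: tert-butyldimethylsilyl chloride, CC(C)(C)[Si](C)(C)Cl
Why: Imidazole-promoted silylation of the secondary alcohol puts a non-participating, non-migrating ether on O3 before C4 is ionised; the Lewis-acid-free conditions leave the labile C4 methyl ether alone.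

Step 10
Reactants: 15 tert-butyl{[(2R,3S)-4-methoxy-5,7-bis(methoxymethoxy)-2-[4-(methoxymethoxy)phenyl]-6,8-diprenylchroman-3-yl]oxy}dimethylsilane
Product: 16 (2R,3S)-3-(tert-butyldimethylsilyloxy)-5,7-bis(methoxymethoxy)-2-[4-(methoxymethoxy)phenyl]-6,8-diprenylchroman-4-ol (C4 epimers)
Conditions: pyridinium p-toluenesulfonate (cat.), acetone–H2O, 40 °C
Reagents that add atoms: water, O
Why: Acid-catalysed solvolysis: the benzylic methyl ether on the 2,4,6-trioxygenated ring A ionises under very mild acid and the cation is captured by the large excess of water, while aryl MOM ethers and the alkyl TBS ether should survive the pyridinium salt.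

Step 11
Reactants: 16 (2R,3S)-3-(tert-butyldimethylsilyloxy)-5,7-bis(methoxymethoxy)-2-[4-(methoxymethoxy)phenyl]-6,8-diprenylchroman-4-ol
Product: 17 (2R,3R)-3-(tert-butyldimethylsilyloxy)-5,7-bis(methoxymethoxy)-2-[4-(methoxymethoxy)phenyl]-6,8-diprenylchroman-4-one
Conditions: Dess–Martin periodinane, CH2Cl2, 0 °C to rt
Reagents that add atoms: none
Why: Dess–Martin oxidation of the benzylic secondary alcohol gives the aryl ketone without base, so both C4 epimers converge on one ketone and the α-silyloxy centre C3 and C2 are not epimerised; the prenyl alkenes are inert to the periodinane.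

Step 12
Reactants: 17 (2R,3R)-3-(tert-butyldimethylsilyloxy)-5,7-bis(methoxymethoxy)-2-[4-(methoxymethoxy)phenyl]-6,8-diprenylchroman-4-one
Product: 18 6,8-diprenylaromadendrin, (2R,3R)-3,5,7-trihydroxy-2-(4-hydroxyphenyl)-6,8-diprenylchroman-4-one
Conditions: 3 M aq. HCl, MeOH, 40 °C
Reagents that add atoms: none
Why: Acid-catalysed acetal exchange and silyl ether solvolysis in methanol cleave the three aryl MOM ethers and the TBS ether in one operation; the trans-dihydroflavonol is configurationally stable in acid, and moderate temperature and short exposure should limit cyclisation of the prenyl groups onto the freed phenols.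

**Compound list**

1 | 2,4,6-trihydroxybenzaldehyde | O=Cc1c(O)cc(O)cc1O | starting material
2 | prenyl bromide (1-bromo-3-methylbut-2-ene) | CC(C)=CCBr | starting material
3 | 2,4,6-trihydroxy-3,5-diprenylbenzaldehyde | CC(C)=CCc1c(O)c(CC=C(C)C)c(O)c(C=O)c1O | intermediate
4 | 2-hydroxy-4,6-bis(methoxymethoxy)-3,5-diprenylbenzaldehyde | CC(C)=CCc1c(OCOC)c(CC=C(C)C)c(O)c(C=O)c1OCOC | intermediate
5 | 4-hydroxybenzaldehyde | O=Cc1ccc(O)cc1 | starting material
6 | 4-(methoxymethoxy)benzaldehyde | COCOc1ccc(C=O)cc1 | intermediate
7 | bis(4,4,5,5-tetramethyl-1,3,2-dioxaborolan-2-yl)methane | CC1(C)OB(CB2OC(C)(C)C(C)(C)O2)OC1(C)C | starting material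
8 | (E)-2-[4-(methoxymethoxy)phenyl]ethenylboronic acid pinacol ester | COCOc1ccc(/C=C/B2OC(C)(C)C(C)(C)O2)cc1 | intermediate
9 | potassium (E)-trifluoro{2-[4-(methoxymethoxy)phenyl]ethenyl}borate | COCOc1ccc(/C=C/[B-](F)(F)F)cc1.[K+] | intermediate
10 | (E)-2-[4-(methoxymethoxy)phenyl]ethenyl benzoate | O=C(O/C=C/c1ccc(OCOC)cc1)c1ccccc1 | intermediate
11 | 2-(dimethoxymethyl)-3,5-bis(methoxymethoxy)-4,6-diprenylphenol (dimethyl acetal of 4; not isolated) | COC(OC)c1c(O)c(CC=C(C)C)c(OCOC)c(CC=C(C)C)c1OCOC | intermediate
12 | 6-(methoxymethylidene)-3,5-bis(methoxymethoxy)-2,4-diprenylcyclohexa-2,4-dien-1-one (4-methoxy ortho-quinone methide, reacting as its O-protonated phosphate ion pair; not isolated) | COC=C1C(=O)C(CC=C(C)C)=C(OCOC)C(CC=C(C)C)=C1OCOC | intermediate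
13 | (2R,3S)-4-methoxy-5,7-bis(methoxymethoxy)-2-[4-(methoxymethoxy)phenyl]-6,8-diprenylchroman-3-yl benzoate (2,3-trans, C4 epimers) | CC(C)=CCc1c(OCOC)c(CC=C(C)C)c2c(c1OCOC)C(OC)[C@H](OC(=O)c1ccccc1)[C@@H](c1ccc(OCOC)cc1)O2 | intermediate
14 | (2R,3S)-4-methoxy-5,7-bis(methoxymethoxy)-2-[4-(methoxymethoxy)phenyl]-6,8-diprenylchroman-3-ol (C4 epimers) | CC(C)=CCc1c(OCOC)c(CC=C(C)C)c2c(c1OCOC)C(OC)[C@H](O)[C@@H](c1ccc(OCOC)cc1)O2 | intermediate
15 | tert-butyl{[(2R,3S)-4-methoxy-5,7-bis(methoxymethoxy)-2-[4-(methoxymethoxy)phenyl]-6,8-diprenylchroman-3-yl]oxy}dimethylsilane (C4 epimers) | CC(C)=CCc1c(OCOC)c(CC=C(C)C)c2c(c1OCOC)C(OC)[C@H](O[Si](C)(C)C(C)(C)C)[C@@H](c1ccc(OCOC)cc1)O2 | intermediate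
16 | (2R,3S)-3-(tert-butyldimethylsilyloxy)-5,7-bis(methoxymethoxy)-2-[4-(methoxymethoxy)phenyl]-6,8-diprenylchroman-4-ol (C4 epimers) | CC(C)=CCc1c(OCOC)c(CC=C(C)C)c2c(c1OCOC)C(O)[C@H](O[Si](C)(C)C(C)(C)C)[C@@H](c1ccc(OCOC)cc1)O2 | intermediate
17 | (2R,3R)-3-(tert-butyldimethylsilyloxy)-5,7-bis(methoxymethoxy)-2-[4-(methoxymethoxy)phenyl]-6,8-diprenylchroman-4-one | CC(C)=CCc1c(OCOC)c(CC=C(C)C)c2c(c1OCOC)C(=O)[C@H](O[Si](C)(C)C(C)(C)C)[C@@H](c1ccc(OCOC)cc1)O2 | intermediate
18 | 6,8-diprenylaromadendrin, (2R,3R)-3,5,7-trihydroxy-2-(4-hydroxyphenyl)-6,8-diprenylchroman-4-one | CC(C)=CCc1c(O)c(CC=C(C)C)c2c(c1O)C(=O)[C@H](O)[C@@H](c1ccc(O)cc1)O2 | target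

**Step count and risks**

Total step count: 12. Longest linear sequence: 10 steps (steps 3 to 12, from 4-hydroxybenzaldehyde); the ring A branch (steps 1 and 2) joins at step 7.

Steps most likely to fail:

1. Step 7 (Proposed new method). The weakly nucleophilic enol ester may fail to intercept the strongly stabilised oxocarbenium ion, or the addition may proceed with poor facial or endo/exo selectivity, so that the C2/C3 pair is formed in low enantiomeric purity. The fallback uses known chemistry; it sets out from 4, draws on 6, and returns to the route at 18.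
   - Excess MeMgBr in THF at 0 °C should add to the aldehyde of 4 to give racemic 1-[2-hydroxy-4,6-bis(methoxymethoxy)-3,5-diprenylphenyl]ethanol F1.
   - MnO2 in CH2Cl2 should oxidise this benzylic alcohol to 1-[2-hydroxy-4,6-bis(methoxymethoxy)-3,5-diprenylphenyl]ethanone F2.
   - NaH and MOMCl in DMF should cap the chelated phenol to give 1-[2,4,6-tris(methoxymethoxy)-3,5-diprenylphenyl]ethanone F3.
   - Claisen–Schmidt condensation of F3 with aldehyde 6 (KOH, EtOH) should give (E)-3-[4-(methoxymethoxy)phenyl]-1-[2,4,6-tris(methoxymethoxy)-3,5-diprenylphenyl]prop-2-en-1-one F4.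
   - Juliá–Colonna epoxidation (poly-L-leucine, urea–H2O2, DBU, THF) attacks only the electron-poor enone and should give [(2R,3S)-3-[4-(methoxymethoxy)phenyl]oxiran-2-yl][2,4,6-tris(methoxymethoxy)-3,5-diprenylphenyl]methanone F5.
   - HCl in MeOH then removes the four MOM groups, and the freed 2'-phenol opens the epoxide at the benzylic carbon with inversion (6-endo) to give 18; C3 keeps the configuration of the epoxide α-carbon.

2. Step 1. Geminal over-alkylation to dearomatised dienones and O-alkylation may compete with the second C-prenylation, so that little of the symmetrical di-C-prenyl compound is formed. The fallback sets out from 1 and returns at 4, bypassing 3.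
   - Selective protection (MOMCl, i-Pr2NEt, CH2Cl2) should give 2-hydroxy-4,6-bis(methoxymethoxy)benzaldehyde F6.
   - N-iodosuccinimide in DMF should iodinate the only two free ring positions to give 2-hydroxy-3,5-diiodo-4,6-bis(methoxymethoxy)benzaldehyde F7.
   - Twofold Stille coupling with tributyl(3-methylbut-2-enyl)stannane (Pd(PPh3)4, DMF, 90 °C), which transfers the prenyl group through its unsubstituted terminus, should deliver 4.

3. Step 12. Acid-induced cyclisation of a prenyl group onto a freed ortho phenol (chroman formation), or addition of HCl or methanol across a prenyl double bond, may occur during the protic deprotection. The fallback sets out from 17 and returns at 18; no Brønsted acid meets a free ortho-prenylphenol.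
   - TMSOTf and 2,2'-bipyridyl in CH2Cl2 at 0 °C should exchange the three aryl MOM acetals for trimethylsilyl ethers, giving (2R,3R)-3-(tert-butyldimethylsilyloxy)-6,8-diprenyl-5,7-bis(trimethylsilyloxy)-2-[4-(trimethylsilyloxy)phenyl]chroman-4-one F8.
   - Pyridine-buffered HF·pyridine in THF should then remove all four silyl groups to give 18.

Further compounds
F1 | step 7 | 1-[2-hydroxy-4,6-bis(methoxymethoxy)-3,5-diprenylphenyl]ethanol (racemic) | CC(O)c1c(O)c(CC=C(C)C)c(OCOC)c(CC=C(C)C)c1OCOC
F2 | step 7 | 1-[2-hydroxy-4,6-bis(methoxymethoxy)-3,5-diprenylphenyl]ethanone | CC(=O)c1c(O)c(CC=C(C)C)c(OCOC)c(CC=C(C)C)c1OCOC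
F3 | step 7 | 1-[2,4,6-tris(methoxymethoxy)-3,5-diprenylphenyl]ethanone | CC(=O)c1c(OCOC)c(CC=C(C)C)c(OCOC)c(CC=C(C)C)c1OCOC
F4 | step 7 | (E)-3-[4-(methoxymethoxy)phenyl]-1-[2,4,6-tris(methoxymethoxy)-3,5-diprenylphenyl]prop-2-en-1-one | COCOc1ccc(/C=C/C(=O)c2c(OCOC)c(CC=C(C)C)c(OCOC)c(CC=C(C)C)c2OCOC)cc1
F5 | step 7 | [(2R,3S)-3-[4-(methoxymethoxy)phenyl]oxiran-2-yl][2,4,6-tris(methoxymethoxy)-3,5-diprenylphenyl]methanone | O=C([C@@H]1O[C@H]1c1ccc(OCOC)cc1)c1c(OCOC)c(CC=C(C)C)c(OCOC)c(CC=C(C)C)c1OCOC
F6 | step 1 | 2-hydroxy-4,6-bis(methoxymethoxy)benzaldehyde | COCOc1cc(O)c(C=O)c(OCOC)c1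
F7 | step 1 | 2-hydroxy-3,5-diiodo-4,6-bis(methoxymethoxy)benzaldehyde | COCOc1c(I)c(O)c(C=O)c(OCOC)c1I
F8 | step 12 | (2R,3R)-3-(tert-butyldimethylsilyloxy)-6,8-diprenyl-5,7-bis(trimethylsilyloxy)-2-[4-(trimethylsilyloxy)phenyl]chroman-4-one | CC(C)=CCc1c(O[Si](C)(C)C)c(CC=C(C)C)c2c(c1O[Si](C)(C)C)C(=O)[C@H](O[Si](C)(C)C(C)(C)C)[C@@H](c1ccc(O[Si](C)(C)C)cc1)O2
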